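**Retrosynthetic overview**

1. The target is a (3S)-6,7-dimethoxychroman carrying a 2,3-dimethoxy-1,4-benzoquinone at C-3; the quinone ring is disconnected at the bond between its two methoxy-bearing carbons, C-2 and C-3.
2. Enabling feature: in the quinone ring, C-2 and C-3 are each the α-carbon of one carbonyl (C-1, C-4), and these carbonyls are held cis by the C-5=C-6 alkene. The ring is therefore the oxidatively cyclised, aromatised bis-enol form of a (Z)-1,6-dimethoxyhex-3-ene-2,5-dione.
3. That Z-ene-1,4-dione is the oxidatively opened form of a 2,5-bis(methoxymethyl)furan, a temporary ring that fixes the Z geometry and is removed in step 6. Its bis-silyl enol ether, a tetra-oxygenated (Z)-hexatriene, is closed at the anode to the protected hydroquinone.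
4. The C-3 stereocentre is set earlier by iridium-catalysed asymmetric hydrogenation of a 3-furyl-2H-chromene, made by palladium-catalysed α-arylation of 6,7-dimethoxychroman-4-one with the 3-bromofuran, reduction and dehydration.
5. Ring order: benzopyran (bought as the chromanone) and furan (bought), furan opened, quinone carbocycle closed (step 8), quinone oxidation level reached (step 9).

Key step: step 8

Remark: 3-bromo-2,5-dimethylfuran (1) and 6,7-dimethoxychroman-4-one (4) are taken as catalogue compounds; quinone locants C-1 to C-6 follow 2,3-dimethoxy-5-substituted 1,4-benzoquinone numbering.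

**Route**

Step 1
Reactants: 1 3-bromo-2,5-dimethylfuran
Product: 3 3-bromo-2,5-bis(methoxymethyl)furan, via 3-bromo-2,5-bis(bromomethyl)furan 2 (not isolated)
Conditions: NBS (2.1 equiv), AIBN (cat.), PhCF3, 80 °C; filter; then NaOMe (2.5 equiv), MeOH, 0 °C to rt
Reagents that add atoms: sodium methoxide, [Na+].[O-]C
Why: Wohl–Ziegler radical bromination of the two furfurylic methyl groups followed by SN2 methanolysis of the labile bis(bromomethyl)furan, a sequence that avoids electrophilic attack on the α-positions of an alkoxymethylfuran and leaves the ring bromide in place.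

Step 2
Reactants: 3 3-bromo-2,5-bis(methoxymethyl)furan; 4 6,7-dimethoxychroman-4-one
Product: 5 rac-3-[2,5-bis(methoxymethyl)furan-3-yl]-6,7-dimethoxychroman-4-one
Conditions: Pd(OAc)2 (5 mol %), P(t-Bu)3·HBF4 (10 mol %), NaOt-Bu (2.2 equiv), toluene, 80 °C
Reagents that add atoms: none
Why: palladium-catalysed α-arylation of a ketone enolate, a reaction type established for chroman-4-ones with (hetero)aryl bromides, in which the more acidic product rests as its enolate and is not arylated twice; the C-3 centre forms racemic and is erased two steps later.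

Step 3
Reactants: 5 rac-3-[2,5-bis(methoxymethyl)furan-3-yl]-6,7-dimethoxychroman-4-one
Product: 6 3-[2,5-bis(methoxymethyl)furan-3-yl]-6,7-dimethoxychroman-4-ol (racemic cis/trans mixture)
Conditions: NaBH4, MeOH/THF, 0 °C to rt
Reagents that add atoms: none
Why: hydride reduction of the aryl ketone, the diastereomer mixture being of no consequence because both sp3 centres become sp2 in the next step.

Step 4
Reactants: 6 3-[2,5-bis(methoxymethyl)furan-3-yl]-6,7-dimethoxychroman-4-ol
Product: 7 3-[2,5-bis(methoxymethyl)furan-3-yl]-6,7-dimethoxy-2H-chromene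
Conditions: PPTS (10 mol %), 4 Å molecular sieves, toluene (dilute), 80 °C
Reagents that add atoms: none
Why: acid-catalysed E1 dehydration through a benzylic cation stabilised by the para 7-methoxy group and the ortho ring oxygen, giving the 3,4-alkene conjugated with both the arene and the furan.

Step 5
Reactants: 7 3-[2,5-bis(methoxymethyl)furan-3-yl]-6,7-dimethoxy-2H-chromene
Product: 8 (3S)-3-[2,5-bis(methoxymethyl)furan-3-yl]-6,7-dimethoxychroman
Conditions: H2 (50 bar), [Ir(cod)(t-Bu-PHOX)]BArF (2 mol %, ligand enantiomer chosen to give 3S), CH2Cl2, rt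
Reagents that add atoms: none
Why: iridium-catalysed asymmetric hydrogenation of a trisubstituted 3-aryl-2H-chromene (the isoflavene substrate class) with an N,P-ligated catalyst, in which the chiral ligand controls the face of hydrogen delivery to C-3 and its hand is chosen to give 3S, while the fully substituted furan double bonds are too hindered to be reduced.

Step 6
Reactants: 8 (3S)-3-[2,5-bis(methoxymethyl)furan-3-yl]-6,7-dimethoxychroman
Product: 9 (3Z)-3-[(3S)-6,7-dimethoxychroman-3-yl]-1,6-dimethoxyhex-3-ene-2,5-dione
Conditions: mCPBA (1.05 equiv), NaHCO3, CH2Cl2, −20 to 0 °C, dark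
Reagents that add atoms: 3-chloroperoxybenzoic acid (mCPBA), OOC(=O)c1cccc(Cl)c1
Why: peracid oxidation of a 2,5-dialkylfuran (epoxidation of one ring double bond, then ring opening) is the standard unmasking of a (Z)-ene-1,4-dione, the Z geometry being fixed by the furan ring and the C-3 centre being untouched under the buffered conditions.

Step 7
Reactants: 9 (3Z)-3-[(3S)-6,7-dimethoxychroman-3-yl]-1,6-dimethoxyhex-3-ene-2,5-dione
Product: 10 (3S)-3-[(1Z,3Z,5Z)-2,5-bis(tert-butyldimethylsilyloxy)-1,6-dimethoxyhexa-1,3,5-trien-3-yl]-6,7-dimethoxychroman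
Conditions: 9 added to TBSOTf (2.5 equiv) and Et3N (5 equiv), CH2Cl2, −78 to 0 °C; filtration through Et3N-deactivated silica
Reagents that add atoms: tert-butyldimethylsilyl trifluoromethanesulfonate (TBSOTf), CC(C)(C)[Si](C)(C)OS(=O)(=O)C(F)(F)F
Why: soft enolisation with a silyl triflate and a tertiary amine converts both ketones into silyl enol ethers toward their only α-CH2 groups, low temperature and excess amine being chosen so that O-silylation outruns aldol closure and γ-deprotonation, and the terminal enol-ether geometry being of no consequence.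

Step 8
Reactants: 10 (3S)-3-[(1Z,3Z,5Z)-2,5-bis(tert-butyldimethylsilyloxy)-1,6-dimethoxyhexa-1,3,5-trien-3-yl]-6,7-dimethoxychroman
Product: 11 (3S)-3-[2,5-bis(tert-butyldimethylsilyloxy)-3,4-dimethoxyphenyl]-6,7-dimethoxychroman
Conditions: undivided cell, reticulated vitreous carbon anode, Pt cathode, Bu4NPF6 (0.1 M), 2,6-lutidine (4 equiv), CH2Cl2/MeCN 4:1, controlled anode potential set by cyclic voltammetry just past the first wave of 10, about 2.1 F/mol, 0 °C
Reagents that add atoms: none
Why: Proposed new method: One-electron oxidation at the anode of the tetra-oxygenated (Z)-hexatriene of 10, expected to be by far the most easily oxidised π-system in the molecule, should give a radical cation whose two terminal methoxy-bearing carbons, held within bonding distance by the Z-alkene inherited from the furan, join to give the 5,6-dimethoxy-1,4-bis(silyloxy)cyclohexa-1,3-diene radical cation (should thermal disrotatory closure of the triene come first, the same diene is simply oxidised at the anode). Proton loss to 2,6-lutidine, a second electron transfer and a second proton loss (an ECE sequence) then aromatise the new ring to the hydroquinone bis-silyl ether 11, and the cathode turns the two protons into H2. The closest known reaction types are the anodic and chemical oxidative coupling of two silyl enol ethers to 1,4-diketones, the anodic coupling of enol-ether radical cations with electron-rich olefins, and the thermal 6π-electrocyclisation of (Z)-hexatrienes followed by dehydrogenation; new is their use to build a fully substituted hydroquinone ring from an open chain. The only ring closed is the carbocycle of the future quinone, by 6-endo carbon–carbon bond formation between the two enol-ether β-carbons (the radical-cation counterpart of a 6π-electrocyclisation); the two sp3 centres formed in passing are erased on aromatisation, so no new stereocentre has to be controlled and C-3 of the chroman is a spectator. The step needs chemoselective oxidation of the triene beside the 1,2,4-trialkoxybenzene ring, which the four oxygen donors on a conjugated triene and potentiostatic control should secure, and it needs the electrolysis to stop at the hydroquinone level, which is expected because the bis-silylated tetra-oxygenated arene 11 with its twisted vicinal methoxy groups should be harder to oxidise than 10. Aromatisation by proton loss and not by loss of methanol is favoured by the base and by the acid-free, oxidising medium.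

Step 9
Reactants: 11 (3S)-3-[2,5-bis(tert-butyldimethylsilyloxy)-3,4-dimethoxyphenyl]-6,7-dimethoxychroman
Product: 13 5-[(3S)-6,7-dimethoxychroman-3-yl]-2,3-dimethoxycyclohexa-2,5-diene-1,4-dione, via hydroquinone 12 (not isolated)
Conditions: Bu4NF (2.2 equiv), AcOH (2.2 equiv), THF, 0 °C; then Ag2O (3 equiv), rt, dark
Reagents that add atoms: none
Why: fluoride cleavage of the two aryl silyl ethers under acetic acid buffering, then two-electron hydroquinone-to-quinone oxidation with Ag2O, conditions mild enough to spare the 1,2,4-trialkoxybenzene ring and the C-3 centre.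

**Compound list**

1 | 3-bromo-2,5-dimethylfuran | Cc1cc(Br)c(C)o1 | starting material
2 | 3-bromo-2,5-bis(bromomethyl)furan (formed in the flask, not isolated) | BrCc1cc(Br)c(CBr)o1 | intermediate
3 | 3-bromo-2,5-bis(methoxymethyl)furan | COCc1cc(Br)c(COC)o1 | intermediate
4 | 6,7-dimethoxychroman-4-one | COc1cc2OCCC(=O)c2cc1OC | starting material
5 | rac-3-[2,5-bis(methoxymethyl)furan-3-yl]-6,7-dimethoxychroman-4-one | COCc1cc(C2COc3cc(OC)c(OC)cc3C2=O)c(COC)o1 | intermediate
6 | 3-[2,5-bis(methoxymethyl)furan-3-yl]-6,7-dimethoxychroman-4-ol (racemic cis/trans mixture) | COCc1cc(C2COc3cc(OC)c(OC)cc3C2O)c(COC)o1 | intermediate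
7 | 3-[2,5-bis(methoxymethyl)furan-3-yl]-6,7-dimethoxy-2H-chromene | COCc1cc(C2=Cc3cc(OC)c(OC)cc3OC2)c(COC)o1 | intermediate
8 | (3S)-3-[2,5-bis(methoxymethyl)furan-3-yl]-6,7-dimethoxychroman | COCc1cc([C@H]2COc3cc(OC)c(OC)cc3C2)c(COC)o1 | intermediate
9 | (3Z)-3-[(3S)-6,7-dimethoxychroman-3-yl]-1,6-dimethoxyhex-3-ene-2,5-dione | COCC(=O)/C=C(/[C@H]1COc2cc(OC)c(OC)cc2C1)C(=O)COC | intermediate
10 | (3S)-3-[(1Z,3Z,5Z)-2,5-bis(tert-butyldimethylsilyloxy)-1,6-dimethoxyhexa-1,3,5-trien-3-yl]-6,7-dimethoxychroman | CO/C=C(\O[Si](C)(C)C(C)(C)C)/C([C@H]1COc2cc(OC)c(OC)cc2C1)=C\C(O[Si](C)(C)C(C)(C)C)=C\OC | intermediate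
11 | (3S)-3-[2,5-bis(tert-butyldimethylsilyloxy)-3,4-dimethoxyphenyl]-6,7-dimethoxychroman | COc1c(O[Si](C)(C)C(C)(C)C)cc([C@H]2COc3cc(OC)c(OC)cc3C2)c(O[Si](C)(C)C(C)(C)C)c1OC | intermediate
12 | 2-[(3S)-6,7-dimethoxychroman-3-yl]-5,6-dimethoxybenzene-1,4-diol (formed in the flask, not isolated) | COc1c(O)cc([C@H]2COc3cc(OC)c(OC)cc3C2)c(O)c1OC | intermediate
13 | 5-[(3S)-6,7-dimethoxychroman-3-yl]-2,3-dimethoxycyclohexa-2,5-diene-1,4-dione | COC1=C(OC)C(=O)C([C@H]2COc3cc(OC)c(OC)cc3C2)=CC1=O | target

**Step count and risks**

Total steps: 9. Longest linear sequence: 9 steps (1 to 13); compound 4 enters at step 2.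

Steps most likely to fail:

Step 8 (proposed new method). The radical cation may be consumed before its termini meet: intermolecular coupling and oligomerisation, capture by adventitious nucleophiles, loss of methanol from the cyclised intermediate instead of proton loss, or electron transfer from the dimethoxychroman ring if the potential window proves narrower than expected. The fallback uses known chemistry and sets out from 10. Heating in toluene at 110 °C with a little Et3N should bring about thermal disrotatory 6π-electrocyclisation to (3S)-3-[cis-5,6-dimethoxy-1,4-bis(tert-butyldimethylsilyloxy)cyclohexa-1,3-dien-2-yl]-6,7-dimethoxychroman F1. Dehydrogenation of this cyclohexadiene with DDQ and 2,6-lutidine in CH2Cl2 at 0 °C should then give the arene, and the route is rejoined at 11.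

Step 7. Deprotonation may occur at the γ-methine (the C-3 hydrogen of the chroman, vinylogous to one ketone) in competition with the methoxymethyl groups, which would erode the configuration set in step 5; five-ring aldol closure of the mono-enol ether is a lesser risk. The fallback moves ring construction ahead of the stereocentre and sets out from 7:
- Photo-oxygenation (O2, tetraphenylporphyrin, visible light, CH2Cl2, −78 °C, then Me2S) should open the furan selectively to (3Z)-3-(6,7-dimethoxy-2H-chromen-3-yl)-1,6-dimethoxyhex-3-ene-2,5-dione F2, which has no stereocentre to lose.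
- Silylation as in step 7 should give 3-[(1Z,3Z,5Z)-2,5-bis(tert-butyldimethylsilyloxy)-1,6-dimethoxyhexa-1,3,5-trien-3-yl]-6,7-dimethoxy-2H-chromene F3.
- Ring closure as in step 8 should give 3-[2,5-bis(tert-butyldimethylsilyloxy)-3,4-dimethoxyphenyl]-6,7-dimethoxy-2H-chromene F4.
- Iridium-catalysed asymmetric hydrogenation of this 3-aryl-2H-chromene, under the conditions of step 5, sets C-3 last and rejoins the route at 11.

Step 5. Facial discrimination in hydrogen delivery may be poor, because the 3-substituent is an ortho-substituted, ether-bearing heteroarene that can bind the cationic iridium centre; partial reduction of the furan is also possible. The fallback sets out from 5: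
- Asymmetric transfer hydrogenation with dynamic kinetic resolution (RuCl(p-cymene)(TsDPEN), HCO2H/Et3N, 40 °C, catalyst hand chosen accordingly) should give the cis alcohol (3S,4S)-3-[2,5-bis(methoxymethyl)furan-3-yl]-6,7-dimethoxychroman-4-ol F5. C-3 is set through rapid enolisation of the ketone and catalyst-controlled hydride delivery.
- Conversion to the xanthate O-{(3S,4S)-3-[2,5-bis(methoxymethyl)furan-3-yl]-6,7-dimethoxychroman-4-yl} S-methyl carbonodithioate F6 (NaH, CS2, MeI, THF, 0 °C).
- Barton–McCombie deoxygenation (Bu3SnH, AIBN, toluene, 80 °C) removes the benzylic oxygen without touching C-3 and rejoins the route at 8.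

**Further compounds**

F1 | step 8 | (3S)-3-[cis-5,6-dimethoxy-1,4-bis(tert-butyldimethylsilyloxy)cyclohexa-1,3-dien-2-yl]-6,7-dimethoxychroman (one of the two cis diastereomers shown) | CO[C@@H]1[C@H](OC)C(O[Si](C)(C)C(C)(C)C)=C([C@H]2COc3cc(OC)c(OC)cc3C2)C=C1O[Si](C)(C)C(C)(C)C
F2 | step 7 | (3Z)-3-(6,7-dimethoxy-2H-chromen-3-yl)-1,6-dimethoxyhex-3-ene-2,5-dione | COCC(=O)/C=C(/C1=Cc2cc(OC)c(OC)cc2OC1)C(=O)COC
F3 | step 7 | 3-[(1Z,3Z,5Z)-2,5-bis(tert-butyldimethylsilyloxy)-1,6-dimethoxyhexa-1,3,5-trien-3-yl]-6,7-dimethoxy-2H-chromene | CO/C=C(\O[Si](C)(C)C(C)(C)C)/C(C1=Cc2cc(OC)c(OC)cc2OC1)=C\C(O[Si](C)(C)C(C)(C)C)=C\OC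
F4 | step 7 | 3-[2,5-bis(tert-butyldimethylsilyloxy)-3,4-dimethoxyphenyl]-6,7-dimethoxy-2H-chromene | COc1c(O[Si](C)(C)C(C)(C)C)cc(C2=Cc3cc(OC)c(OC)cc3OC2)c(O[Si](C)(C)C(C)(C)C)c1OC
F5 | step 5 | (3S,4S)-3-[2,5-bis(methoxymethyl)furan-3-yl]-6,7-dimethoxychroman-4-ol | COCc1cc([C@H]2COc3cc(OC)c(OC)cc3[C@H]2O)c(COC)o1
F6 | step 5 | O-{(3S,4S)-3-[2,5-bis(methoxymethyl)furan-3-yl]-6,7-dimethoxychroman-4-yl} S-methyl carbonodithioate | COCc1cc([C@H]2COc3cc(OC)c(OC)cc3[C@H]2OC(=S)SC)c(COC)o1
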